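## Structural features

The target consists of two 2-phenylchromane-3,5,7-triol (flavan-3-ol) units: rings A (phloroglucinol-type arene), C (dihydropyran) and B (phenyl) form the upper unit, and rings D, F and E play the same roles in the lower unit. The units are joined only by the bond from sp3 C4 of ring C to aromatic C8′ of ring D, so C4 is a diarylmethine whose two aryl groups each carry two ortho oxygen substituents. Ring C holds three contiguous stereocentres, C2 (R), C3 (R) and C4 (R), with phenyl and hydroxyl cis and hydroxyl and the C4 aryl group trans; ring F holds C2′ (R) and C3′ (R), cis, next to the C4′ methylene group. Rings B and E are unsubstituted phenyl rings, so the lower unit is the 3′,4′-dideoxy congener of (−)-epicatechin and not (−)-epicatechin itself: the chiral-pool material has the correct C2′/C3′ configuration, but both catechol oxygens must be removed. The fragile points are six phenols on two very electron-rich rings (air oxidation, C-alkylation), the benzylic C2–O1 and C2′–O1′ ether bonds, the acid-labile C4–C8′ bond, and epimerisation at C2 of the free polyphenol in base. The real difficulty is the crowded C4 centre, which must be formed with defined configuration next to the less stable 2,3-cis arrangement, and at C8′ rather than C6′. The key step exploits the vicinal pair O1 on benzylic C2 and O3 on C3 of ring C: with O1 moved to C3 and the free oxygen placed on C2, ring C becomes a trans-2,3-disubstituted 2,3-dihydrobenzofuran with an α-hydroxybenzyl side chain, and the reverse 1,2-shift of O1 with entry of a carboxylate at C3 rebuilds ring C with both centres inverted.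

## Logic of the disconnections

**24 to 22.** The five benzyl–oxygen bonds and the acetyl–oxygen bond at C3 are cut. All phenols and the C3′ hydroxyl stay masked as ethers that leave in one neutral operation, and the C3 oxygen arrives as an ester from the key step. This reduces the end game to 23 and then 22. The forward steps must cleave an ester without base-sensitive free phenols present (hence acetate first) and then hydrogenolyse without touching the C2–O1, C2′–O1′ and C4–C8′ bonds.

**22 to 19 (through 21 and 20).** The O1–C2 bond and the C3–acetate bond are cut and O1 is reconnected to C3. The 2,3-cis-3,4-trans triad of a chroman is hard to set directly, whereas a trans-disubstituted five-membered ring plus one carbinol centre are each accessible by reagent control. The three ring stereocentres are thereby reduced to those of 19. The forward step must displace a benzylic sulfonate by the ring oxygen with inversion and open the bridged ion 21 at the non-benzylic carbon, again with inversion.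

**19 to 18.** The C–H bond at the carbinol carbon is cut. The ketone is the direct product of an annulation with a phenacyl ylide and is epimerisable towards the trans isomer. The forward step must deliver hydride to one face of an aryl ketone that carries a bulky α-branch.

**18 to 16 and 17.** The furan O1–C2 and C2–C3 bonds are cut (a [4+1] disconnection). One annulation then creates the diarylmethine centre, the ring and the trans relationship, and the partners are an o-quinone methide and a one-carbon ylide. The forward step must control the face of attack on the methide carbon of 16 and close the ring trans.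

**16 to 15 and 11; 15 to 8; 17 to 14; 14 to 12 and 13.** The bond from the methide carbon to C8′ is cut, so the upper aryl ring arrives as an aldehyde and the lower unit as an aryl nucleophile. This fixes the 4→8 regiochemistry through the position of the halogen in 8. The phenol oxygen ortho to the formyl group of 11 must carry a group that can migrate and leave, and the exchange of 8 to 15 must not disturb the benzyl ethers. The C–N bond of 17 is cut to reach 14, which is assembled from 12 and 13.

**8 back to 1 (through 7, 6, 5, 4, 3 and 2).** The C8′–Br bond, the two C–H bonds of ring E that replace the catechol C–O bonds, the three benzyl ethers and the catechol ketal are removed in turn. Rings D and F and both lower-unit stereocentres then come intact from 1. The forward sequence must distinguish the catechol from the other three hydroxyls (done by ring-forming ketalisation) and reduce two aryl triflates without hydrogenolysing benzyl ethers.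

**11 to 10 to 9.** The carbonate and two benzyl ethers are cut. The forward steps must leave exactly one ortho hydroxyl of 9 free for the carbonate.

## Other disconnections considered

**Alternative 1:** The cut is through O1–C8a and O1′–C8a′, which leads back to the open-chain dibromo diol A1. In the forward key step a palladium catalyst with a bulky binaphthyl dialkylphosphine and a carbonate base would couple each benzylic alkoxide with its aryl bromide (Buchwald–Hartwig-type etherification), closing rings C and F to give the hexa-O-benzyl dimer A2.
- In its favour: the carbinol C–O bonds are not broken, so C2 and C2′ are retained. No cation is formed anywhere near C2 or C4. The reaction class is established, which is a point on which it is better than the chosen plan. A2 needs only one hydrogenolysis to reach 24, one step fewer after the key step.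
- Against it here: A1 already contains the crowded C4 diarylmethine and five stereocentres on an open chain, so the central problem is moved, not solved. Ring F, which the chosen plan takes intact from 1, would be rebuilt. The aryl bromides are electron-rich and flanked by the diarylmethine, so oxidative addition and C–O reductive elimination would be slow, and β-hydride elimination of the secondary benzylic alkoxides to ketones would compete twice.
- Comparison: mechanistically it is the safer ring closure. Structurally and in step count it should be clearly longer, because the stereocentres are not drawn from the chiral pool. The two plans are equal in needing a separate asymmetric solution for C4.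

**Alternative 2:** The cut is through C3–C4 and O1–C2. In the forward key step, acid would release the o-quinone methide 16 from the benzhydrol A3 and add the (Z)-β-silylstyrene A4 across C4 and O1 in a hetero-Diels–Alder reaction. This would give the 3-silylchroman A5, and Tamao–Fleming oxidation would lead to 23.
- In its favour: ring C and all three of its stereocentres would arise in one step from the same quinone methide the chosen plan uses. The cis alkene maps onto 2,3-cis, and the benzylic, β-silyl-stabilised charge directs O1 to C2. It would save about three steps (no carbonyl reduction, no rearrangement), which makes it the better plan in step economy.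
- Against it here: a styrene is a weak partner for a donor-stabilised quinone methide. A stepwise cationic course would allow bond rotation (loss of the cis relationship) and loss of the silyl group from the β-silyl cation instead of ring closure. Nothing but the remote lower-unit centres would control the face at C4 or the endo/exo sense that sets 3,4-trans. The hindered secondary silane must still be oxidised.
- Comparison: the two plans are equal in depending on the hindered methide carbon of 16 and on face selectivity there. The chosen plan pairs 16 with a strong carbon nucleophile and has a chiral leaving group for control.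

**Alternative 3:** The cut is through C4–C4a. In the forward key step a Lewis acid would open the trans epoxide of the aryl ether A6 at C4, the ring A carbon ortho to O1 would attack with inversion, and the product would be A7, which is identical with 23.
- In its favour: the C3 hydroxyl is released free, so the acetate cleavage is saved, a point on which it is better. The two ortho positions of the ring A ether are equivalent, so there is no regiochemical question. Epoxide–arene cyclisation is a known reaction class, whereas the chosen key step is not.
- Against it here: the epoxide carbon C4 is benzylic to the trioxygenated ring D, so A6 would ionise very easily. An open cation removes the stereospecific link between epoxide and C4 configuration and opens hydride-shift pathways to a ketone. A6 also needs an aryl ether at benzylic C2 of defined configuration, made by O-alkylation of a phloroglucinol-type phenol that prefers C-alkylation.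
- Comparison: both plans pass through a three-membered oxygen-bridged cation that must be opened anti. The chosen plan places that ion away from the most electron-rich ring. Step counts should be similar.

Key step: step 12

Remark (assumption): the cinchona alkaloid 13 is chosen so that the derived ylide 17 attacks the face of 16 that gives the (3R) diarylmethine of 18, and 16 is drawn with the aryl group syn to the carbonyl oxygen.

## Route

Step 1
Reactants: 1 (−)-epicatechin
Product: 2 3′,4′-O-(diphenylmethylene)-(−)-epicatechin [(2R,3R)-2-(2,2-diphenyl-1,3-benzodioxol-5-yl)chromane-3,5,7-triol]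
Conditions: Ph2CCl2, K2CO3, MeCN, rt, argon; dilute aqueous acid work-up
Reagents that add atoms: dichlorodiphenylmethane, ClC(Cl)(c1ccccc1)c1ccccc1
Why: Ketalisation by double O-alkylation: only the ortho-dihydroxy pair can close the five-membered 2,2-diphenyl-1,3-benzodioxole, whereas the other hydroxyls can at most form α-chloro ethers that hydrolyse back on work-up. No stereocentre is touched at room temperature.

Step 2
Reactants: 2 3′,4′-O-(diphenylmethylene)-(−)-epicatechin
Product: 4 3,5,7-tri-O-benzyl-3′,4′-O-(diphenylmethylene)-(−)-epicatechin, via 5,7-di-O-benzyl ketal 3 (not isolated)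
Conditions: BnBr (2.2 equiv), K2CO3, DMF, rt; then NaH, BnBr (1.2 equiv), Bu4NI (cat.), 0 °C to rt
Reagents that add atoms: benzyl bromide, BrCc1ccccc1
Why: Williamson ether synthesis in two stages: carbonate alkylates the two phenols, then the alkoxide made with NaH alkylates the secondary C3 hydroxyl. Etherifying the phenols before the strong base is added suppresses C-benzylation of the phloroglucinol ring.

Step 3
Reactants: 4 3,5,7-tri-O-benzyl-3′,4′-O-(diphenylmethylene)-(−)-epicatechin
Product: 5 3,5,7-tri-O-benzyl-(−)-epicatechin [4-[(2R,3R)-3,5,7-tris(benzyloxy)chroman-2-yl]benzene-1,2-diol]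
Conditions: AcOH–H2O (4:1), 90 °C
Reagents that add atoms: none
Why: Acid hydrolysis of the diaryl ketal through the well-stabilised diphenyl(aryloxy)carbenium ion. Benzyl aryl and benzyl alkyl ethers are stable to hot aqueous acetic acid.

Step 4
Reactants: 5 3,5,7-tri-O-benzyl-(−)-epicatechin
Product: 6 4-[(2R,3R)-3,5,7-tris(benzyloxy)chroman-2-yl]-1,2-phenylene bis(trifluoromethanesulfonate)
Conditions: Tf2O, pyridine, CH2Cl2, 0 °C
Reagents that add atoms: trifluoromethanesulfonic anhydride, FC(F)(F)S(=O)(=O)OS(=O)(=O)C(F)(F)F
Why: O-Sulfonylation of the two phenols; every other oxygen function is an ether.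

Step 5
Reactants: 6 catechol bis(triflate)
Product: 7 (2R,3R)-3,5,7-tris(benzyloxy)-2-phenylchromane
Conditions: Pd(OAc)2 (10 mol %), 1,1′-bis(diphenylphosphino)ferrocene, HCO2H, Et3N, DMF, 70 °C
Reagents that add atoms: none
Why: Palladium-catalysed formate reduction of aryl triflates: zerovalent palladium inserts into each C–OTf bond, formate replaces triflate and loses CO2, and reductive elimination forms the C–H bond. A homogeneous phosphine complex should not hydrogenolyse benzyl ethers.

Step 6
Reactants: 7 (2R,3R)-3,5,7-tris(benzyloxy)-2-phenylchromane
Product: 8 (2R,3R)-3,5,7-tris(benzyloxy)-8-bromo-2-phenylchromane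
Conditions: NBS (1.0 equiv), CH2Cl2, −40 to 0 °C
Reagents that add atoms: N-bromosuccinimide, BrN1C(=O)CCC1=O
Why: Electrophilic aromatic bromination. C8, between O1 and the C7 benzyloxy group, is the most reactive position of 5,7-dialkoxyflavans; C6 reacts only with excess reagent, and the phenyl ring is now unactivated.

Step 7
Reactants: 9 2,4,6-trihydroxybenzaldehyde
Product: 10 2,4-bis(benzyloxy)-6-hydroxybenzaldehyde
Conditions: BnBr (2.05 equiv), K2CO3, DMF, 0 °C to rt
Reagents that add atoms: benzyl bromide, BrCc1ccccc1
Why: Williamson ether synthesis. The para hydroxyl and one ortho hydroxyl are alkylated; the remaining ortho hydroxyl is held in a hydrogen bond to the formyl oxygen and is the least nucleophilic, so the reaction should stop at the bis-ether.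

Step 8
Reactants: 10 2,4-bis(benzyloxy)-6-hydroxybenzaldehyde
Product: 11 3,5-bis(benzyloxy)-2-formylphenyl tert-butyl carbonate
Conditions: Boc2O, i-Pr2NEt, DMAP (cat.), THF, rt
Reagents that add atoms: di-tert-butyl dicarbonate, CC(C)(C)OC(=O)OC(=O)OC(C)(C)C
Why: DMAP-catalysed O-acylation to the aryl carbonate. A carbonate is used instead of a third benzyl ether because it can migrate to the benzylic alkoxide in step 10 and then leave, which is what releases the o-quinone methide.

Step 9
Reactants: 12 2-bromoacetophenone; 13 quinidine or quinine
Product: 14 N-(2-oxo-2-phenylethyl)quinidinium or -quininium bromide (alkylated at the quinuclidine nitrogen)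
Conditions: THF, rt; filtration of the salt
Reagents that add atoms: none
Why: Menshutkin quaternisation. The quinuclidine nitrogen is far more nucleophilic than the quinoline nitrogen, and the salt should precipitate.

Step 10
Reactants: 8 (2R,3R)-3,5,7-tris(benzyloxy)-8-bromo-2-phenylchromane; 11 3,5-bis(benzyloxy)-2-formylphenyl tert-butyl carbonate; 14 N-(2-oxo-2-phenylethyl)quinidinium or -quininium bromide, used as whichever pseudoenantiomer delivers the (3R) diarylmethine
Product: 18 [(2S,3R)-4,6-bis(benzyloxy)-3-{(2R,3R)-3,5,7-tris(benzyloxy)-2-phenylchroman-8-yl}-2,3-dihydro-1-benzofuran-2-yl](phenyl)methanone, via aryllithium 15 (not isolated), via o-quinone methide 16 (not isolated), via ammonium ylide 17 (not isolated)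
Conditions: n-BuLi, THF, −78 °C; 11, −78 to −20 °C; then 14, Cs2CO3, CH2Cl2, −20 °C to rt
Reagents that add atoms: none
Why: Bromine–lithium exchange gives 15, which adds to the formyl group of 11; the alkoxide takes over the Boc group and the phenoxide expels tert-butyl carbonate (acyl transfer then 1,4-elimination) to give 16. The carbonyl-stabilised ylide 17 adds to the methide carbon and the phenoxide displaces the ammonium group in a 5-exo-tet SN2 closure ([4+1] annulation of an o-quinone methide with an onium ylide). The cinchona leaving group selects the face of 16 and so sets the diarylmethine centre (3R); the benzoyl and aryl groups end trans (2S) because the betaine equilibrates at its acidic C–N carbon before closure and the ketone can epimerise to the more stable isomer.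

Step 11
Reactants: 18 trans-2-benzoyl-3-aryl-2,3-dihydrobenzofuran
Product: 19 (S)-[(2S,3R)-4,6-bis(benzyloxy)-3-{(2R,3R)-3,5,7-tris(benzyloxy)-2-phenylchroman-8-yl}-2,3-dihydro-1-benzofuran-2-yl](phenyl)methanol
Conditions: (S)-Me-CBS oxazaborolidine (0.5 equiv), BH3·SMe2, THF, −20 °C; MeOH quench
Reagents that add atoms: none
Why: Corey–Bakshi–Shibata reduction. With phenyl as the larger group of the catalyst-bound ketone, the (S)-catalyst should deliver hydride to the face that gives the (S)-carbinol; the Felkin–Anh preference (C–O1 bond anti to the incoming hydride) points to the same face, so catalyst and substrate control should be matched.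

Step 12
Reactants: 19 (S)-carbinol of the trans-dihydrobenzofuran
Product: 22 (2R,3R,4R)-5,7-bis(benzyloxy)-2-phenyl-4-[(2R,3R)-3,5,7-tris(benzyloxy)-2-phenylchroman-8-yl]chroman-3-yl acetate (penta-O-benzyl dimer 3-O-acetate), via mesylate 20 (not isolated), via bridged oxonium ion 21 (not isolated)
Conditions: Ms2O, 2,6-lutidine, CH2Cl2, −20 °C; then Zn(OAc)2, AcOH, toluene, 0 to 45 °C
Reagents that add atoms: zinc diacetate, CC(=O)[O-].CC(=O)[O-].[Zn+2]; methanesulfonic anhydride, CS(=O)(=O)OS(C)(=O)=O (its mesyl group is carried only by 20 and 21)
Why: Proposed new method: sulfonylation of the benzylic hydroxyl gives 20, in which the ring oxygen O1 can stand antiperiplanar to the C–OMs bond and displace it in a 3-exo-tet SN2 step with inversion, giving the bicyclic aryloxiranium ion 21; zinc-bound acetate then attacks the ring carbon of 21 (old furan C2, new C3) anti to O1, which breaks the old O1–C bond, leaves O1 on the benzylic carbon (new C2) and enlarges the five-membered ring to ring C. The closest known reaction type is the stereospecific Zn(OAc)2-mediated enlargement of 2-(1-sulfonyloxyalkyl)tetrahydrofurans to 3-acyloxytetrahydropyrans through bicyclic oxonium ions, extended here from a dialkyl ether oxygen and an unactivated carbon to an aryl ether oxygen and a benzylic carbon. Ring C is therefore not closed by a direct cyclisation but by the 3-exo-tet closure followed by cleavage of the bond shared by the two small rings, a net five-to-six ring enlargement. C2 is set by inversion at the carbinol carbon and is dictated by the (S) centre from step 11; C3 is set by inversion at the old furan C2 and is dictated by the trans ring substitution from step 10; C4 is untouched, so the (S),(2S,3R) array should map onto 2,3-cis-3,4-trans. The step needs participation of O1 in preference to direct substitution or a free benzylic cation, and opening of 21 at C3 in preference to C2. Participation is favoured by the low-polarity medium, by the absence of free chloride or acetate ions (anhydride instead of sulfonyl chloride, a weak hindered base, covalently bound zinc acetate) and by the unsubstituted phenyl ring, which stabilises an open cation only modestly. Opening at C3 is favoured because acetate approaches that carbon on the face away from the C4 aryl group and gives a secondary, non-benzylic ester in a six-membered ring that cannot ionise again, whereas capture at C2 only returns a benzylic ester of the starting skeleton with net retention.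

Step 13
Reactants: 22 penta-O-benzyl dimer 3-O-acetate
Product: 23 (2R,3R,4R)-5,7-bis(benzyloxy)-2-phenyl-4-[(2R,3R)-3,5,7-tris(benzyloxy)-2-phenylchroman-8-yl]chroman-3-ol
Conditions: K2CO3 (cat.), MeOH–THF (1:1), rt
Reagents that add atoms: none
Why: Base-catalysed transesterification (Zemplén-type methanolysis) of the secondary acetate. Ethers and the C4–C8′ bond are inert, and with all phenols still benzylated there is no base-sensitive or epimerisable site.

Step 14
Reactants: 23 penta-O-benzyl dimer with free C3 hydroxyl
Product: 24 (2R,3R)-2-phenyl-8-[(2R,3R,4R)-3,5,7-trihydroxy-2-phenylchroman-4-yl]chromane-3,5,7-triol (target)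
Conditions: H2 (1 atm), Pd(OH)2 on carbon, THF–MeOH–H2O, rt
Reagents that add atoms: none
Why: Hydrogenolysis of the five benzyl ethers. The cyclic benzylic C2–O1 and C2′–O1′ bonds and the C4–C8′ bond of flavan-3-ol oligomers are expected to survive these neutral conditions, and no stereocentre is affected.

## Compound list

1 | (−)-epicatechin, (2R,3R)-2-(3,4-dihydroxyphenyl)chromane-3,5,7-triol | Oc1cc(O)c2c(c1)O[C@H](c1ccc(O)c(O)c1)[C@H](O)C2 | starting material
2 | 3′,4′-O-(diphenylmethylene)-(−)-epicatechin | Oc1cc(O)c2c(c1)O[C@H](c1ccc3OC(c4ccccc4)(c4ccccc4)Oc3c1)[C@H](O)C2 | intermediate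
3 | 5,7-di-O-benzyl-3′,4′-O-(diphenylmethylene)-(−)-epicatechin (not isolated) | c1ccccc1COc1cc(OCc3ccccc3)c2c(c1)O[C@H](c1ccc3OC(c4ccccc4)(c4ccccc4)Oc3c1)[C@H](O)C2 | intermediate
4 | 3,5,7-tri-O-benzyl-3′,4′-O-(diphenylmethylene)-(−)-epicatechin | c1ccccc1COc1cc(OCc3ccccc3)c2c(c1)O[C@H](c1ccc3OC(c4ccccc4)(c4ccccc4)Oc3c1)[C@H](OCc1ccccc1)C2 | intermediate
5 | 3,5,7-tri-O-benzyl-(−)-epicatechin (free catechol) | c1ccccc1COc1cc(OCc3ccccc3)c2c(c1)O[C@H](c1ccc(O)c(O)c1)[C@H](OCc1ccccc1)C2 | intermediate
6 | 4-[(2R,3R)-3,5,7-tris(benzyloxy)chroman-2-yl]-1,2-phenylene bis(trifluoromethanesulfonate) | c1ccccc1COc1cc(OCc3ccccc3)c2c(c1)O[C@H](c1ccc(OS(=O)(=O)C(F)(F)F)c(OS(=O)(=O)C(F)(F)F)c1)[C@H](OCc1ccccc1)C2 | intermediate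
7 | (2R,3R)-3,5,7-tris(benzyloxy)-2-phenylchromane | c1ccccc1COc1cc(OCc3ccccc3)c2c(c1)O[C@H](c1ccccc1)[C@H](OCc1ccccc1)C2 | intermediate
8 | (2R,3R)-3,5,7-tris(benzyloxy)-8-bromo-2-phenylchromane | Brc1c(OCc2ccccc2)cc(OCc2ccccc2)c2c1O[C@H](c1ccccc1)[C@H](OCc1ccccc1)C2 | intermediate
9 | 2,4,6-trihydroxybenzaldehyde | O=Cc1c(O)cc(O)cc1O | starting material
10 | 2,4-bis(benzyloxy)-6-hydroxybenzaldehyde | O=Cc1c(O)cc(OCc2ccccc2)cc1OCc1ccccc1 | intermediate
11 | 3,5-bis(benzyloxy)-2-formylphenyl tert-butyl carbonate | O=Cc1c(OC(=O)OC(C)(C)C)cc(OCc2ccccc2)cc1OCc1ccccc1 | intermediate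
12 | 2-bromoacetophenone | O=C(CBr)c1ccccc1 | starting material
13 | quinidine or quinine, (5-ethenylquinuclidin-2-yl)(6-methoxyquinolin-4-yl)methanol (one pseudoenantiomer, drawn without stereodescriptors here and in 14 and 17) | C=CC1CN2CCC1CC2C(O)c1ccnc2ccc(OC)cc12 | starting material
14 | N-(2-oxo-2-phenylethyl)quinidinium or -quininium bromide | [Br-].C=CC1C[N+]2(CC(=O)c3ccccc3)CCC1CC2C(O)c1ccnc2ccc(OC)cc12 | intermediate
15 | [(2R,3R)-3,5,7-tris(benzyloxy)-2-phenylchroman-8-yl]lithium (not isolated) | [Li]c1c(OCc2ccccc2)cc(OCc2ccccc2)c2c1O[C@H](c1ccccc1)[C@H](OCc1ccccc1)C2 | intermediate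
16 | 3,5-bis(benzyloxy)-6-{[(2R,3R)-3,5,7-tris(benzyloxy)-2-phenylchroman-8-yl]methylidene}cyclohexa-2,4-dien-1-one, aryl group syn to C=O (not isolated) | O=C1C=C(OCc2ccccc2)C=C(OCc2ccccc2)/C1=C/c1c(OCc2ccccc2)cc(OCc2ccccc2)c2c1O[C@H](c1ccccc1)[C@H](OCc1ccccc1)C2 | intermediate
17 | N-quinidinium or N-quininium 2-oxo-2-phenylethanide, the ylide of 14 (not isolated) | C=CC1C[N+]2([CH-]C(=O)c3ccccc3)CCC1CC2C(O)c1ccnc2ccc(OC)cc12 | intermediate
18 | [(2S,3R)-4,6-bis(benzyloxy)-3-{(2R,3R)-3,5,7-tris(benzyloxy)-2-phenylchroman-8-yl}-2,3-dihydro-1-benzofuran-2-yl](phenyl)methanone | O=C(c1ccccc1)[C@H]1Oc2cc(OCc3ccccc3)cc(OCc3ccccc3)c2[C@@H]1c1c(OCc2ccccc2)cc(OCc2ccccc2)c2c1O[C@H](c1ccccc1)[C@H](OCc1ccccc1)C2 | intermediate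
19 | (S)-[(2S,3R)-4,6-bis(benzyloxy)-3-{(2R,3R)-3,5,7-tris(benzyloxy)-2-phenylchroman-8-yl}-2,3-dihydro-1-benzofuran-2-yl](phenyl)methanol | O[C@@H](c1ccccc1)[C@H]1Oc2cc(OCc3ccccc3)cc(OCc3ccccc3)c2[C@@H]1c1c(OCc2ccccc2)cc(OCc2ccccc2)c2c1O[C@H](c1ccccc1)[C@H](OCc1ccccc1)C2 | intermediate
20 | methanesulfonate of 19, (S) at the benzylic carbon (not isolated) | CS(=O)(=O)O[C@@H](c1ccccc1)[C@H]1Oc2cc(OCc3ccccc3)cc(OCc3ccccc3)c2[C@@H]1c1c(OCc2ccccc2)cc(OCc2ccccc2)c2c1O[C@H](c1ccccc1)[C@H](OCc1ccccc1)C2 | intermediate
21 | aryloxiranium ion bridging the benzylic carbon and the old furan C2, as methanesulfonate (not isolated) | c1ccccc1[C@H]1[O+]2c3cc(OCc4ccccc4)cc(OCc4ccccc4)c3[C@H](c3c(OCc4ccccc4)cc(OCc4ccccc4)c4c3O[C@H](c3ccccc3)[C@H](OCc3ccccc3)C4)[C@@H]12.CS(=O)(=O)[O-] | intermediate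
22 | (2R,3R,4R)-5,7-bis(benzyloxy)-2-phenyl-4-[(2R,3R)-3,5,7-tris(benzyloxy)-2-phenylchroman-8-yl]chroman-3-yl acetate | c1ccccc1COc1cc(OCc3ccccc3)c2c(c1)O[C@H](c1ccccc1)[C@H](OC(C)=O)[C@H]2c1c(OCc2ccccc2)cc(OCc2ccccc2)c2c1O[C@H](c1ccccc1)[C@H](OCc1ccccc1)C2 | intermediate
23 | (2R,3R,4R)-5,7-bis(benzyloxy)-2-phenyl-4-[(2R,3R)-3,5,7-tris(benzyloxy)-2-phenylchroman-8-yl]chroman-3-ol | c1ccccc1COc1cc(OCc3ccccc3)c2c(c1)O[C@H](c1ccccc1)[C@H](O)[C@H]2c1c(OCc2ccccc2)cc(OCc2ccccc2)c2c1O[C@H](c1ccccc1)[C@H](OCc1ccccc1)C2 | intermediate
24 | (2R,3R)-2-phenyl-8-[(2R,3R,4R)-3,5,7-trihydroxy-2-phenylchroman-4-yl]chromane-3,5,7-triol | Oc1cc(O)c2c(c1)O[C@H](c1ccccc1)[C@H](O)[C@H]2c1c(O)cc(O)c2c1O[C@H](c1ccccc1)[C@H](O)C2 | target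

## Step count and least certain steps

Total step count: 14. Longest linear sequence: 11 steps (steps 1 to 6 and 10 to 14, from 1 to 24).

**Step 12 (Proposed new method).** Three things are most likely to go wrong.
- Acetate may capture the bridged ion 21 at its benzylic carbon and not at C3, which returns the unrearranged skeleton. The benzylic carbon carries the larger share of the positive charge.
- The sulfonate may ionise to an open benzylic cation, with loss of configuration at C2 or loss of a proton towards the aromatic benzofuran. An aryl ether oxygen is a weaker neighbouring group than the dialkyl ether oxygen of the precedent.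
- The C7′ benzyloxy oxygen may participate through a six-membered ring, with loss of its benzyl group.

The fallback uses known flavan chemistry and sets out from 7. Benzylic oxidation at C4 with DDQ in CH2Cl2 containing 2-ethoxyethanol would give the 4β-(2-ethoxyethoxy) derivative of 7, F1. Ionisation of F1 with catalytic TMSOTf at −78 °C in the presence of excess 7 would form the C4–C8′ bond trans to the C3 substituent and give the hexa-O-benzyl dimer F2. Hydrogenolysis of F2 over Pd(OH)2 on carbon would return to the route at 24.

**Step 10.** The bulky ylide 17 may add only slowly to the methide carbon of 16, which is flanked on both sides by ortho substituents. The remote stereocentres of the chroman give no help with face selectivity and may oppose the reagent. The quinone methide may also oligomerise or take up tert-butoxide.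

The fallback sets out from 8 and 11. 16 would be generated as in step 10 and quenched with aqueous NaHCO3, which adds water to give the benzhydrol F3 (either carbinol epimer). A BINOL-derived chiral phosphoric acid such as TRIP, with the enantiomer chosen for the (3R) diarylmethine centre, would then regenerate the quinone methide from F3 as a hydrogen-bonded ion pair and mediate its [4+1] annulation with 2-diazo-1-phenylethanone, with loss of dinitrogen, to give the cis ketone F4. Epimerisation of F4 at the carbon next to the carbonyl group with DBU would return to the route at 18.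

**Step 11.** Hydride delivery may show poor or reversed facial selectivity, because the α-branch of the ketone is large enough to compete with phenyl as the "large" group in the catalyst complex.

The fallback sets out from 18. The ketone would be reduced with whichever reagent proves cleanly selective for the other face (the enantiomeric oxazaborolidine, or a chelating borohydride) to give the (R)-carbinol F5. Mitsunobu inversion of F5 with 4-nitrobenzoic acid, PPh3 and diisopropyl azodicarboxylate would give the (S)-4-nitrobenzoate F6, and methanolysis of F6 with K2CO3 in MeOH would return to the route at 19.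

## Further compounds

F1 | step 12 | 4β-(2-ethoxyethoxy) derivative of 7, (2R,3R)-3,5,7-tris(benzyloxy)-4-(2-ethoxyethoxy)-2-phenylchromane with the C4 oxygen trans to the C3 oxygen | c1ccccc1COc1cc(OCc3ccccc3)c2c(c1)O[C@H](c1ccccc1)[C@H](OCc1ccccc1)[C@H]2OCCOCC
F2 | step 12 | hexa-O-benzyl dimer, (2R,3R,4R)-3,5,7-tris(benzyloxy)-2-phenyl-4-[(2R,3R)-3,5,7-tris(benzyloxy)-2-phenylchroman-8-yl]chromane | c1ccccc1COc1cc(OCc3ccccc3)c2c(c1)O[C@H](c1ccccc1)[C@H](OCc1ccccc1)[C@H]2c1c(OCc2ccccc2)cc(OCc2ccccc2)c2c1O[C@H](c1ccccc1)[C@H](OCc1ccccc1)C2
F3 | step 10 | [2,4-bis(benzyloxy)-6-hydroxyphenyl][(2R,3R)-3,5,7-tris(benzyloxy)-2-phenylchroman-8-yl]methanol, either carbinol epimer | OC(c1c(O)cc(OCc2ccccc2)cc1OCc1ccccc1)c1c(OCc2ccccc2)cc(OCc2ccccc2)c2c1O[C@H](c1ccccc1)[C@H](OCc1ccccc1)C2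
F4 | step 10 | cis ketone, [(2R,3R)-4,6-bis(benzyloxy)-3-{(2R,3R)-3,5,7-tris(benzyloxy)-2-phenylchroman-8-yl}-2,3-dihydro-1-benzofuran-2-yl](phenyl)methanone | O=C(c1ccccc1)[C@@H]1Oc2cc(OCc3ccccc3)cc(OCc3ccccc3)c2[C@@H]1c1c(OCc2ccccc2)cc(OCc2ccccc2)c2c1O[C@H](c1ccccc1)[C@H](OCc1ccccc1)C2
F5 | step 11 | (R)-carbinol epimer of 19 | O[C@H](c1ccccc1)[C@H]1Oc2cc(OCc3ccccc3)cc(OCc3ccccc3)c2[C@@H]1c1c(OCc2ccccc2)cc(OCc2ccccc2)c2c1O[C@H](c1ccccc1)[C@H](OCc1ccccc1)C2
F6 | step 11 | (S)-4-nitrobenzoate of 19 | O=C(O[C@@H](c1ccccc1)[C@H]1Oc2cc(OCc3ccccc3)cc(OCc3ccccc3)c2[C@@H]1c1c(OCc2ccccc2)cc(OCc2ccccc2)c2c1O[C@H](c1ccccc1)[C@H](OCc1ccccc1)C2)c1ccc(cc1)[N+](=O)[O-]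
A1 | alternative 1 | open-chain dibromo diol, both benzylic carbinols free and bromine on C8a and C8a′ | c1ccccc1COc1cc(OCc3ccccc3)c(c(Br)c1)[C@@H]([C@@H](OCc1ccccc1)[C@H](O)c1ccccc1)c1c(OCc2ccccc2)cc(OCc2ccccc2)c(C[C@@H](OCc2ccccc2)[C@H](O)c2ccccc2)c1Br
A2 | alternative 1 | hexa-O-benzyl dimer (same compound as F2) | c1ccccc1COc1cc(OCc3ccccc3)c2c(c1)O[C@H](c1ccccc1)[C@H](OCc1ccccc1)[C@H]2c1c(OCc2ccccc2)cc(OCc2ccccc2)c2c1O[C@H](c1ccccc1)[C@H](OCc1ccccc1)C2
A3 | alternative 2 | ring A/ring D benzhydrol (same compound as F3), either carbinol epimer | OC(c1c(O)cc(OCc2ccccc2)cc1OCc1ccccc1)c1c(OCc2ccccc2)cc(OCc2ccccc2)c2c1O[C@H](c1ccccc1)[C@H](OCc1ccccc1)C2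
A4 | alternative 2 | (Z)-benzyldimethyl(2-phenylethenyl)silane | C[Si](C)(Cc1ccccc1)/C=C\c1ccccc1
A5 | alternative 2 | hexa-O-benzyl dimer skeleton with benzyldimethylsilyl at C3 in place of the C3 oxygen | c1ccccc1COc1cc(OCc3ccccc3)c2c(c1)O[C@H](c1ccccc1)[C@H]([Si](C)(C)Cc1ccccc1)[C@H]2c1c(OCc2ccccc2)cc(OCc2ccccc2)c2c1O[C@H](c1ccccc1)[C@H](OCc1ccccc1)C2
A6 | alternative 3 | 3,5-bis(benzyloxy)phenyl ether of the benzylic carbinol carrying the trans C3–C4 epoxide with the lower unit on C4 | c1ccccc1COc1cc(OCc2ccccc2)cc(c1)O[C@H](c1ccccc1)[C@@H]1O[C@H]1c1c(OCc2ccccc2)cc(OCc2ccccc2)c2c1O[C@H](c1ccccc1)[C@H](OCc1ccccc1)C2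
A7 | alternative 3 | penta-O-benzyl dimer with free C3 hydroxyl (same compound as 23) | c1ccccc1COc1cc(OCc3ccccc3)c2c(c1)O[C@H](c1ccccc1)[C@H](O)[C@H]2c1c(OCc2ccccc2)cc(OCc2ccccc2)c2c1O[C@H](c1ccccc1)[C@H](OCc1ccccc1)C2
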